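The depside is cut at its aryl ester into a ring A acid and a ring B phenol, and ring B is not made by substituting an arene but assembled from acyclic pieces. Its substitution pattern, carboxyl on C1, oxygen on C2 and C4, propyl on C6, is exactly that of a cyclohexane-1,3-dione carrying an ester. Dibenzyl malonate 1 and (E)-hept-3-en-2-one 2 are therefore joined in one operation, through Michael adduct 3, to dione 4 (C1–C6 by conjugate addition, C2–C3 by ring-closing acylation), which is then dehydrogenated. The precursor is simply the pair 1 and 2; the benzyl ester already serves as the final carboxyl protection. Ring A comes from divarinol.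

Key step: step 1

Remark: the target has no stereogenic element, so no configuration has to be set. Ring A is the 4-hydroxy-2-methoxy-6-propylbenzoyl unit and ring B the 2-hydroxy-6-propylbenzoic acid unit, numbered from the carboxyl-bearing carbon. Compound 4 is drawn as the diketone although it should exist largely as an enol. Ring B is aromatised before it is acylated, because an acylated dione would be a labile enol ester and bromine would attack ring A.

Step 1
Reactants: 1 dibenzyl malonate; 2 (E)-hept-3-en-2-one
Product: 4 benzyl 2,4-dioxo-6-propylcyclohexane-1-carboxylate, via Michael adduct 3 (not isolated)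
Conditions: NaH (1.05 equiv), 1 (1.1 equiv), THF, 0 °C to reflux; then 1 M HCl
Reagents that add atoms: none
Why: The sodium enolate of 1 adds in a conjugate sense to C4 of enone 2 (Michael addition, forming the ring B bond C1–C6) to give adduct 3; proton exchange, shuttled by excess malonate and liberated benzyl alcohol, then delivers the methyl-ketone enolate, whose carbon attacks one benzyl ester (Dieckmann-type intramolecular Claisen acylation, forming C2–C3) and expels benzyloxide, which deprotonates the new 1,3-dione and so pulls all preceding equilibria forward. The closest known reaction type is the malonate–enone Michael–Dieckmann annulation that leads to 6-alkyl-dihydroresorcylates. The single ring is closed in a 6-(enolendo)-exo-trig mode, and no other closure competes because the internal ketone enolate could only reach an ester through a four-membered ring. The two new sp3 centres (C1 and C6) are not controlled beyond the thermodynamic preference of the enolisable β-keto ester for the trans arrangement; the product is racemic and both centres are erased in step 2. The step needs 1,4- over 1,2-addition, which the soft, stabilised malonate anion and the unhindered β-carbon of a simple enone secure, and it needs intact benzyl esters, which is why hydride in THF is used so that the only alkoxide ever present is benzyloxide.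

Step 2
Reactants: 4 benzyl 2,4-dioxo-6-propylcyclohexane-1-carboxylate
Product: 6 benzyl 2,4-dihydroxy-6-propylbenzoate, via bromo dione 5 (not isolated)
Conditions: Br2 (1.0 equiv), DMF, 0 °C; then 80 °C
Reagents that add atoms: none
Why: Halogenation–dehydrohalogenation aromatization of a dihydroresorcylate: the enolised dione is brominated at C3, bromide 5 enolises toward C5 on warming and loses HBr by 1,4-elimination, and tautomerisation gives the arene; the single equivalent of bromine is consumed by the dione enol at 0 °C before any arene exists, and the DMF-buffered HBr at 80 °C should spare the benzyl ester.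

Step 3
Reactants: 7 5-propylbenzene-1,3-diol (divarinol)
Product: 9 2,4-dihydroxy-6-propylbenzaldehyde, via aryl iminium chloride 8 (not isolated)
Conditions: POCl3 (1.2 equiv), DMF, 0 °C to rt; then H2O, 50 °C
Reagents that add atoms: N,N-dimethylformamide, CN(C)C=O (formyl carbon); water, O (carbonyl oxygen)
Why: Vilsmeier–Haack formylation, in which the chloroiminium ion attacks the ring carbon ortho to one hydroxyl and para to the other (C4, equivalent to C6 by symmetry) in preference to the crowded C2 between both hydroxyls, as is known for orcinol, and iminium salt 8 is hydrolysed on aqueous work-up.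

Step 4
Reactants: 9 2,4-dihydroxy-6-propylbenzaldehyde
Product: 10 4-(benzyloxy)-2-hydroxy-6-propylbenzaldehyde
Conditions: BnBr (1.05 equiv), K2CO3 (1.1 equiv), acetone, rt
Reagents that add atoms: benzyl bromide, BrCc1ccccc1
Why: Williamson etherification that is selective because the C2 hydroxyl is held in a hydrogen bond to the aldehyde and is less acidic, so one equivalent of halide with a weak base should alkylate only the C4 phenol.

Step 5
Reactants: 10 4-(benzyloxy)-2-hydroxy-6-propylbenzaldehyde
Product: 11 4-(benzyloxy)-2-methoxy-6-propylbenzaldehyde
Conditions: MeI (3 equiv), K2CO3 (2 equiv), DMF, 50 °C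
Reagents that add atoms: iodomethane, CI
Why: Williamson O-methylation of the remaining chelated phenol, the only acidic site left, under more forcing conditions (excess iodomethane in a dipolar aprotic solvent).

Step 6
Reactants: 11 4-(benzyloxy)-2-methoxy-6-propylbenzaldehyde
Product: 12 4-(benzyloxy)-2-methoxy-6-propylbenzoic acid
Conditions: NaClO2, NaH2PO4, 2-methyl-2-butene, t-BuOH/THF/H2O, 0 °C to rt
Reagents that add atoms: sodium chlorite, [Na+].[O-]Cl=O
Why: Pinnick (Lindgren) oxidation, in which chlorous acid converts the hindered, non-enolisable aldehyde into the acid while 2-methyl-2-butene removes hypochlorous acid before it can chlorinate the electron-rich ring; the benzyl and methyl ethers are inert.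

Step 7
Reactants: 12 4-(benzyloxy)-2-methoxy-6-propylbenzoic acid; 6 benzyl 2,4-dihydroxy-6-propylbenzoate
Product: 14 benzyl 4-{[4-(benzyloxy)-2-methoxy-6-propylbenzoyl]oxy}-2-hydroxy-6-propylbenzoate, via mixed anhydride 13 (not isolated)
Conditions: (CF3CO)2O (3 equiv), toluene, rt; then aq. NaHCO3
Reagents that add atoms: none
Why: Esterification through a mixed trifluoroacetic anhydride (the standard depside coupling), in which the 2,6-disubstituted, electron-rich aroyl group of 13 is transferred with acylium-like character to the free C4 phenol of 6 while the C2 hydroxyl stays chelated to the benzyl ester carbonyl; any aryl trifluoroacetate formed is cleaved on bicarbonate work-up.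

Step 8
Reactants: 14 benzyl 4-{[4-(benzyloxy)-2-methoxy-6-propylbenzoyl]oxy}-2-hydroxy-6-propylbenzoate
Product: 15 2-hydroxy-4-[(4-hydroxy-2-methoxy-6-propylbenzoyl)oxy]-6-propylbenzoic acid
Conditions: H2 (1 atm), 10% Pd/C, EtOAc, rt
Reagents that add atoms: none
Why: Catalytic hydrogenolysis should cleave both the benzyl ester and the benzyl aryl ether to toluene under neutral conditions that leave the depside ester, the methyl ether and both arenes untouched.

Compound list
1 | dibenzyl malonate | O=C(CC(=O)OCc1ccccc1)OCc1ccccc1 | starting material
2 | (E)-hept-3-en-2-one | CCC/C=C/C(C)=O | starting material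
3 | dibenzyl 2-(2-oxoheptan-4-yl)propanedioate (Michael adduct, racemic, formed in the flask) | CCCC(CC(C)=O)C(C(=O)OCc1ccccc1)C(=O)OCc1ccccc1 | intermediate
4 | benzyl 2,4-dioxo-6-propylcyclohexane-1-carboxylate (racemic, C1/C6 mixture expected mainly trans, largely enolised) | CCCC1CC(=O)CC(=O)C1C(=O)OCc1ccccc1 | intermediate
5 | benzyl 3-bromo-2,4-dioxo-6-propylcyclohexane-1-carboxylate (stereoisomer mixture, formed in the flask) | CCCC1CC(=O)C(Br)C(=O)C1C(=O)OCc1ccccc1 | intermediate
6 | benzyl 2,4-dihydroxy-6-propylbenzoate | CCCc1cc(O)cc(O)c1C(=O)OCc1ccccc1 | intermediate
7 | 5-propylbenzene-1,3-diol (divarinol) | CCCc1cc(O)cc(O)c1 | starting material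
8 | N-[(2,4-dihydroxy-6-propylphenyl)methylidene]-N-methylmethanaminium chloride (formed in the flask) | CCCc1cc(O)cc(O)c1C=[N+](C)C.[Cl-] | intermediate
9 | 2,4-dihydroxy-6-propylbenzaldehyde | CCCc1cc(O)cc(O)c1C=O | intermediate
10 | 4-(benzyloxy)-2-hydroxy-6-propylbenzaldehyde | CCCc1cc(OCc2ccccc2)cc(O)c1C=O | intermediate
11 | 4-(benzyloxy)-2-methoxy-6-propylbenzaldehyde | CCCc1cc(OCc2ccccc2)cc(OC)c1C=O | intermediate
12 | 4-(benzyloxy)-2-methoxy-6-propylbenzoic acid | CCCc1cc(OCc2ccccc2)cc(OC)c1C(=O)O | intermediate
13 | 4-(benzyloxy)-2-methoxy-6-propylbenzoic trifluoroacetic anhydride (formed in the flask) | CCCc1cc(OCc2ccccc2)cc(OC)c1C(=O)OC(=O)C(F)(F)F | intermediate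
14 | benzyl 4-{[4-(benzyloxy)-2-methoxy-6-propylbenzoyl]oxy}-2-hydroxy-6-propylbenzoate | CCCc1cc(OC(=O)c2c(CCC)cc(OCc3ccccc3)cc2OC)cc(O)c1C(=O)OCc1ccccc1 | intermediate
15 | 2-hydroxy-4-[(4-hydroxy-2-methoxy-6-propylbenzoyl)oxy]-6-propylbenzoic acid | CCCc1cc(OC(=O)c2c(CCC)cc(O)cc2OC)cc(O)c1C(=O)O | target

Total step count: 8.
Longest linear sequence: 6 steps (steps 3, 4, 5, 6, 7 and 8 from divarinol 7). The ring B branch (steps 1 and 2) joins at step 7.

Steps most likely to fail

1. Step 1. In the aprotic medium the sequence may stall at the open-chain adduct because proton transfer to the methyl-ketone enolate is slow, or the enone may be lost to self-condensation before the malonate captures it. The fallback sets out from 2 and runs the annulation in its classical protic form with dimethyl malonate and NaOMe in MeOH at reflux. This should give, through dimethyl 2-(2-oxoheptan-4-yl)propanedioate F1, methyl 2,4-dioxo-6-propylcyclohexane-1-carboxylate F2. The β-keto ester of F2 would then be exchanged with benzyl alcohol (DMAP cat., toluene, reflux with removal of methanol), which returns to the route at 4.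

2. Step 2. Hot HBr may cleave the benzyl ester with subsequent decarboxylation, or the freshly formed resorcylate may be brominated on the ring. The fallback leaves the dehydrogenation logic and sets out from divarinol 7. Chelation-controlled ortho-carboxylation with methyl magnesium carbonate (MeOMgOCO2Me, DMF, 120 °C, then aq. HCl; a Kolbe–Schmitt-type reaction) should give 2,4-dihydroxy-6-propylbenzoic acid F3. Its carboxylate alone would then be alkylated with BnBr and KHCO3 in DMF at rt, which returns to the route at 6.

3. Step 7. Acyl transfer at the doubly ortho-substituted carbonyl may be slow, giving trifluoroacetic acid time to remove the ring A benzyl ether, or acylation may spill over to the C2 hydroxyl or to a ring carbon. The fallback sets out from 12, which with oxalyl chloride and catalytic DMF in CH2Cl2 should give 4-(benzyloxy)-2-methoxy-6-propylbenzoyl chloride F4. This would be added to the potassium C4-phenoxide of 6 (K2CO3, acetone, rt), an acid-free acylation that exploits the higher acidity of the unchelated hydroxyl and returns to the route at 14.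

Further compounds
F1 | step 1 | dimethyl 2-(2-oxoheptan-4-yl)propanedioate | CCCC(CC(C)=O)C(C(=O)OC)C(=O)OC
F2 | step 1 | methyl 2,4-dioxo-6-propylcyclohexane-1-carboxylate | CCCC1CC(=O)CC(=O)C1C(=O)OC
F3 | step 2 | 2,4-dihydroxy-6-propylbenzoic acid | CCCc1cc(O)cc(O)c1C(=O)O
F4 | step 7 | 4-(benzyloxy)-2-methoxy-6-propylbenzoyl chloride | CCCc1cc(OCc2ccccc2)cc(OC)c1C(=O)Cl
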